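**Plan**

1. Numbering: lactone ring O1–C6, side chain C1′–C15′ (hydroxyls on C2′, C4′, C6′). Retrosynthetic cuts, in order: (a) the ring bond C3=C4 (metathesis) and the ester bond C2–O1; (b) C4′–C5′; (c) C3′–C4′; (d) C5–C6.
2. Enabling feature: C4′ is a carbinol between two CH2 groups (C3′, C5′) with oxygen on both β-carbons (C2′, C6′). It is therefore carried as a carbonyl masked in a 1,3-dithiane ring (acyl-anion equivalent), and each flanking O–CH–CH2 unit as a terminal epoxide. The C2′ oxygen lies 1,4 to a silyl group on C4′, so a Brook shift both generates the C4′ carbanion and protects O–C2′.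
3. Forward: the right half is built first (C6 allyl carbinol, C2′–C3′ epoxide, silyl-dithiane at C4′), then C4′ is joined to C5′ of (R)-1,2-epoxyundecane. The dithiane is then hydrolysed, the ketone reduced and the diol masked. The only ring, the lactone, closes in step 13; all helpers (dithiane ring, silyl group, acetonide, PMB) are gone by step 14.
4. Stereochemistry: C6′ from (R)-epichlorohydrin; C2′ from the (R)-butanetriol acetonide 5; C6 by catalyst-controlled allylation; C4′ by hydroxyl-directed 1,3-syn reduction from C6′.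

Key step: step 7

**Route**

Step 1
Reactants: 1 (R)-epichlorohydrin; 2 octylmagnesium bromide
Product: 4 (2R)-2-nonyloxirane, via bromomagnesium chlorohydrin alkoxide 3 (not isolated)
Conditions: CuI (10 mol%), THF, −40 to 0 °C; then 50% aq NaOH, rt, same flask
Reagents that add atoms: none
Why: Copper-catalysed Grignard opening of the epoxide at its CH2 terminus, then base-induced 3-exo-tet closure onto the CH2Cl carbon, should give the epoxide with the R stereocentre of 1 untouched.

Step 2
Reactants: 5 2-[(4R)-2,2-dimethyl-1,3-dioxolan-4-yl]ethan-1-ol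
Product: 6 (2S)-1-[(4R)-2,2-dimethyl-1,3-dioxolan-4-yl]pent-4-en-2-ol
Conditions: allyl acetate (2 equiv), [Ir(cod)Cl]2 (2.5 mol%), (S)-Cl,MeO-BIPHEP (5 mol%), 4-chloro-3-nitrobenzoic acid (10 mol%), Cs2CO3 (20 mol%), THF, 100 °C, sealed tube
Reagents that add atoms: allyl acetate, CC(=O)OCC=C
Why: Krische allylation from the alcohol oxidation level: the iridium catalyst dehydrogenates the primary alcohol in situ and the chiral π-allyliridium C,O-benzoate adds under catalyst control, which should set the new carbinol S (1,3-anti to the dioxolane oxygen); the ligand antipode is the one assigned to give this sense for β-oxygenated primary alcohols.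

Step 3
Reactants: 6 (2S)-1-[(4R)-2,2-dimethyl-1,3-dioxolan-4-yl]pent-4-en-2-ol
Product: 7 (4R)-4-[(2S)-2-[(4-methoxyphenyl)methoxy]pent-4-en-1-yl]-2,2-dimethyl-1,3-dioxolane
Conditions: NaH, 4-methoxybenzyl chloride, Bu4NI (cat.), THF/DMF, 0 °C to rt
Reagents that add atoms: 4-methoxybenzyl chloride, COc1ccc(CCl)cc1
Why: Williamson etherification installs a non-migrating PMB ether that tolerates organolithium reagents and can later be removed in the presence of the silyl ether and acetonide.

Step 4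
Reactants: 7 (4R)-4-[(2S)-2-[(4-methoxyphenyl)methoxy]pent-4-en-1-yl]-2,2-dimethyl-1,3-dioxolane
Product: 8 (2R,4S)-4-[(4-methoxyphenyl)methoxy]hept-6-ene-1,2-diol
Conditions: AcOH/H2O (4:1), 40 °C
Reagents that add atoms: none
Why: Mild acid hydrolysis of the terminal dioxolane should leave the PMB ether and the alkene untouched.

Step 5
Reactants: 8 (2R,4S)-4-[(4-methoxyphenyl)methoxy]hept-6-ene-1,2-diol
Product: 10 (2R)-2-[(2S)-2-[(4-methoxyphenyl)methoxy]pent-4-en-1-yl]oxirane, via primary monotosylate 9 (not isolated)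
Conditions: TsCl (1.05 equiv), Et3N, Bu2SnO (2 mol%), CH2Cl2, 0 °C to rt; then K2CO3, MeOH, rt
Reagents that add atoms: none
Why: Tin-catalysed selective sulfonylation of the primary hydroxyl and intramolecular Williamson (3-exo-tet) closure by the secondary alkoxide should give the epoxide with retention, since no bond to the stereocentre is broken.

Step 6
Reactants: 11 tert-butyl(1,3-dithian-2-yl)dimethylsilane; 10 (2R)-2-[(2S)-2-[(4-methoxyphenyl)methoxy]pent-4-en-1-yl]oxirane
Product: 13 (2R,4S)-1-[2-(tert-butyldimethylsilyl)-1,3-dithian-2-yl]-4-[(4-methoxyphenyl)methoxy]hept-6-en-2-ol, via 2-lithio-2-silyl-1,3-dithiane 12 (not isolated)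
Conditions: 11 (1.2 equiv), t-BuLi (1.15 equiv), Et2O, −78 to −45 °C; then 10, Et2O, −78 to −25 °C; H2O quench
Reagents that add atoms: none
Why: Corey–Seebach alkylation: the lithiated silyl dithiane opens the monosubstituted epoxide at CH2, and in ether without a polar cosolvent the lithium alkoxide should not undergo silyl migration, so the C-silyl carbinol can be isolated and purified before the union.

Step 7
Reactants: 13 (2R,4S)-1-[2-(tert-butyldimethylsilyl)-1,3-dithian-2-yl]-4-[(4-methoxyphenyl)methoxy]hept-6-en-2-ol; 4 (2R)-2-nonyloxirane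
Product: 16 (2R)-1-[2-[(2R,4S)-2-[(tert-butyldimethylsilyl)oxy]-4-[(4-methoxyphenyl)methoxy]hept-6-en-1-yl]-1,3-dithian-2-yl]undecan-2-ol, via lithium alkoxide 14 (not isolated), via silyloxy 2-lithiodithiane 15 (not isolated)
Conditions: n-BuLi (1.0 equiv), Et2O, −78 °C; then 4 (1.2 equiv) in THF/HMPA, −78 °C to rt; H2O quench
Reagents that add atoms: none
Why: Deprotonation of the hydroxyl gives alkoxide 14, which on addition of the polar cosolvent should undergo a 1,4-Brook rearrangement (silicon moves from the dithiane carbon to oxygen through a five-membered siliconate) to unveil the 2-lithio-1,3-dithiane 15; this acyl-anion equivalent opens epoxide 4 by SN2 attack at its terminal CH2, forming the C4′–C5′ bond between the dithiane carbon and the methylene next to the nonyl-bearing carbinol. The closest known reaction type is the solvent-controlled silyl-dithiane linchpin coupling of two epoxides (anion relay chemistry), run here with the first adduct isolated. It is an umpolung union: in the natural polarity of a 1,3-diol both carbons are electrophilic (a carbonyl carbon and an epoxide terminus), and the dithiane reverses one of them. No ring is closed and no stereocentre is created: C6′ keeps the R configuration of 4 because only the unsubstituted epoxide carbon is attacked, and C4′ stays a masked ketone whose configuration is set in step 9. The step needs the silyl shift to precede C–C bond formation and attack at the epoxide terminus only; the 1,4 relationship of oxygen and silicon in 13, the absence of a leaving group β to the carbanion (the silyloxy group is γ) and the steric bias of a monosubstituted epoxide should secure this. The shift leaves O–C2′ silylated and the new C6′ hydroxyl free to direct the later reduction.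

Step 8
Reactants: 16 (2R)-1-[2-[(2R,4S)-2-[(tert-butyldimethylsilyl)oxy]-4-[(4-methoxyphenyl)methoxy]hept-6-en-1-yl]-1,3-dithian-2-yl]undecan-2-ol
Product: 17 (4S,6R,10R)-6-[(tert-butyldimethylsilyl)oxy]-10-hydroxy-4-[(4-methoxyphenyl)methoxy]nonadec-1-en-8-one
Conditions: MeI (10 equiv), CaCO3, MeCN/H2O (9:1), 45 °C
Reagents that add atoms: water, O
Why: S-methylation turns the thioacetal into a sulfonium leaving group that is hydrolysed under buffered, near-neutral conditions, which the alkene, the PMB and silyl ethers and the β-hydroxy ketone should tolerate.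

Step 9
Reactants: 17 (4S,6R,10R)-6-[(tert-butyldimethylsilyl)oxy]-10-hydroxy-4-[(4-methoxyphenyl)methoxy]nonadec-1-en-8-one
Product: 19 (4S,6S,8R,10R)-6-[(tert-butyldimethylsilyl)oxy]-4-[(4-methoxyphenyl)methoxy]nonadec-1-ene-8,10-diol, via diethylboron chelate 18 (not isolated)
Conditions: Et2BOMe (1.1 equiv), THF/MeOH (4:1), −78 °C; NaBH4, −78 °C; AcOH, then evaporation from MeOH (boron leaves as Et2BOMe)
Reagents that add atoms: none
Why: Narasaka–Prasad reduction: only the free C6′ hydroxyl can form the six-membered boron chelate with the ketone (the silyl ether cannot), and external axial hydride delivery to the half-chair should give the 1,3-syn diol, i.e. the R carbinol at C4′, anti to C2′.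

Step 10
Reactants: 19 (4S,6S,8R,10R)-6-[(tert-butyldimethylsilyl)oxy]-4-[(4-methoxyphenyl)methoxy]nonadec-1-ene-8,10-diol
Product: 20 tert-butyl{[(2R,4S)-1-[(4R,6R)-2,2-dimethyl-6-nonyl-1,3-dioxan-4-yl]-4-[(4-methoxyphenyl)methoxy]hept-6-en-2-yl]oxy}dimethylsilane
Conditions: 2,2-dimethoxypropane, PPTS (cat.), CH2Cl2, rt
Reagents that add atoms: 2,2-dimethoxypropane, COC(C)(C)OC
Why: Transacetalisation should give the chair cis-4,6-dialkyl-1,3-dioxane of the syn diol, masking both hydroxyls before the lactone oxygen is freed.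

Step 11
Reactants: 20 tert-butyl{[(2R,4S)-1-[(4R,6R)-2,2-dimethyl-6-nonyl-1,3-dioxan-4-yl]-4-[(4-methoxyphenyl)methoxy]hept-6-en-2-yl]oxy}dimethylsilane
Product: 21 (4S,6R)-6-[(tert-butyldimethylsilyl)oxy]-7-[(4R,6R)-2,2-dimethyl-6-nonyl-1,3-dioxan-4-yl]hept-1-en-4-ol
Conditions: DDQ (1.3 equiv), CH2Cl2/pH 7 buffer (10:1), 0 °C
Reagents that add atoms: none
Why: Oxidative PMB cleavage (benzylic hydride abstraction, hydrolysis of the oxocarbenium ion) under buffered conditions should leave the silyl ether, acetonide and terminal alkene intact.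

Step 12
Reactants: 21 (4S,6R)-6-[(tert-butyldimethylsilyl)oxy]-7-[(4R,6R)-2,2-dimethyl-6-nonyl-1,3-dioxan-4-yl]hept-1-en-4-ol
Product: 22 (4S,6S)-6-[(tert-butyldimethylsilyl)oxy]-7-[(4R,6R)-2,2-dimethyl-6-nonyl-1,3-dioxan-4-yl]hept-1-en-4-yl prop-2-enoate
Conditions: acryloyl chloride, Et3N, DMAP (cat.), CH2Cl2, 0 °C
Reagents that add atoms: acryloyl chloride, C=CC(=O)Cl
Why: O-Acylation of the only free hydroxyl should install the second alkene for ring closure without touching the stereocentre.

Step 13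
Reactants: 22 (4S,6S)-6-[(tert-butyldimethylsilyl)oxy]-7-[(4R,6R)-2,2-dimethyl-6-nonyl-1,3-dioxan-4-yl]hept-1-en-4-yl prop-2-enoate
Product: 23 (6S)-6-[(2S)-2-[(tert-butyldimethylsilyl)oxy]-3-[(4R,6R)-2,2-dimethyl-6-nonyl-1,3-dioxan-4-yl]propyl]-5,6-dihydro-2H-pyran-2-one
Conditions: second-generation Grubbs catalyst (H2IMes)(PCy3)Cl2Ru=CHPh (5 mol%), CH2Cl2 (0.005 M), 40 °C
Reagents that add atoms: none
Why: Ring-closing metathesis between the acrylate and the allyl group should close the six-membered α,β-unsaturated lactone (cis alkene enforced by the ring) with loss of ethene.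

Step 14
Reactants: 23 (6S)-6-[(2S)-2-[(tert-butyldimethylsilyl)oxy]-3-[(4R,6R)-2,2-dimethyl-6-nonyl-1,3-dioxan-4-yl]propyl]-5,6-dihydro-2H-pyran-2-one
Product: 24 (6S)-6-[(2S,4R,6R)-2,4,6-trihydroxypentadecyl]-5,6-dihydro-2H-pyran-2-one
Conditions: 48% aq HF, MeCN, 0 °C to rt
Reagents that add atoms: none
Why: Aqueous HF should cleave the silyl ether and hydrolyse the acetonide in one operation, under acidic conditions in which the unsaturated lactone is expected to survive.

**Compound list**

1 | (2R)-2-(chloromethyl)oxirane, (R)-epichlorohydrin | ClC[C@H]1CO1 | starting material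
2 | octylmagnesium bromide | CCCCCCCC[Mg]Br | starting material
3 | bromomagnesium (2R)-1-chloroundecan-2-olate (formed in the flask) | ClC[C@H](O[Mg]Br)CCCCCCCCC | intermediate
4 | (2R)-2-nonyloxirane, (R)-1,2-epoxyundecane | CCCCCCCCC[C@@H]1CO1 | intermediate
5 | 2-[(4R)-2,2-dimethyl-1,3-dioxolan-4-yl]ethan-1-ol | OCC[C@@H]1COC(C)(C)O1 | starting material
6 | (2S)-1-[(4R)-2,2-dimethyl-1,3-dioxolan-4-yl]pent-4-en-2-ol | C1[C@H](OC(C)(C)O1)C[C@@H](O)CC=C | intermediate
7 | (4R)-4-[(2S)-2-[(4-methoxyphenyl)methoxy]pent-4-en-1-yl]-2,2-dimethyl-1,3-dioxolane | C1[C@H](OC(C)(C)O1)C[C@@H](OCc1ccc(OC)cc1)CC=C | intermediate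
8 | (2R,4S)-4-[(4-methoxyphenyl)methoxy]hept-6-ene-1,2-diol | OC[C@H](O)C[C@@H](OCc1ccc(OC)cc1)CC=C | intermediate
9 | (2R,4S)-2-hydroxy-4-[(4-methoxyphenyl)methoxy]hept-6-en-1-yl 4-methylbenzenesulfonate (formed in the flask) | Cc1ccc(cc1)S(=O)(=O)OC[C@H](O)C[C@@H](OCc1ccc(OC)cc1)CC=C | intermediate
10 | (2R)-2-[(2S)-2-[(4-methoxyphenyl)methoxy]pent-4-en-1-yl]oxirane | C1[C@H](O1)C[C@@H](OCc1ccc(OC)cc1)CC=C | intermediate
11 | tert-butyl(1,3-dithian-2-yl)dimethylsilane | CC(C)(C)[Si](C)(C)C1SCCCS1 | starting material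
12 | tert-butyl(2-lithio-1,3-dithian-2-yl)dimethylsilane (formed in the flask) | CC(C)(C)[Si](C)(C)C1([Li])SCCCS1 | intermediate
13 | (2R,4S)-1-[2-(tert-butyldimethylsilyl)-1,3-dithian-2-yl]-4-[(4-methoxyphenyl)methoxy]hept-6-en-2-ol | CC(C)(C)[Si](C)(C)C1(SCCCS1)C[C@H](O)C[C@@H](OCc1ccc(OC)cc1)CC=C | intermediate
14 | lithium alkoxide of 13 (formed in the flask) | CC(C)(C)[Si](C)(C)C1(SCCCS1)C[C@H](O[Li])C[C@@H](OCc1ccc(OC)cc1)CC=C | intermediate
15 | 2-lithio-2-[(2R,4S)-2-[(tert-butyldimethylsilyl)oxy]-4-[(4-methoxyphenyl)methoxy]hept-6-en-1-yl]-1,3-dithiane (formed in the flask) | [Li]C1(SCCCS1)C[C@H](O[Si](C)(C)C(C)(C)C)C[C@@H](OCc1ccc(OC)cc1)CC=C | intermediate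
16 | (2R)-1-[2-[(2R,4S)-2-[(tert-butyldimethylsilyl)oxy]-4-[(4-methoxyphenyl)methoxy]hept-6-en-1-yl]-1,3-dithian-2-yl]undecan-2-ol | CCCCCCCCC[C@@H](O)CC1(SCCCS1)C[C@H](O[Si](C)(C)C(C)(C)C)C[C@@H](OCc1ccc(OC)cc1)CC=C | intermediate
17 | (4S,6R,10R)-6-[(tert-butyldimethylsilyl)oxy]-10-hydroxy-4-[(4-methoxyphenyl)methoxy]nonadec-1-en-8-one | CCCCCCCCC[C@@H](O)CC(=O)C[C@H](O[Si](C)(C)C(C)(C)C)C[C@@H](OCc1ccc(OC)cc1)CC=C | intermediate
18 | O-diethylboryl derivative (boron chelate) of 17 at the C10 hydroxyl (formed in the flask) | CCCCCCCCC[C@@H](OB(CC)CC)CC(=O)C[C@H](O[Si](C)(C)C(C)(C)C)C[C@@H](OCc1ccc(OC)cc1)CC=C | intermediate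
19 | (4S,6S,8R,10R)-6-[(tert-butyldimethylsilyl)oxy]-4-[(4-methoxyphenyl)methoxy]nonadec-1-ene-8,10-diol | CCCCCCCCC[C@@H](O)C[C@@H](O)C[C@H](O[Si](C)(C)C(C)(C)C)C[C@@H](OCc1ccc(OC)cc1)CC=C | intermediate
20 | tert-butyl{[(2R,4S)-1-[(4R,6R)-2,2-dimethyl-6-nonyl-1,3-dioxan-4-yl]-4-[(4-methoxyphenyl)methoxy]hept-6-en-2-yl]oxy}dimethylsilane (cis-acetonide of 19) | CCCCCCCCC[C@@H]1C[C@H](C[C@H](O[Si](C)(C)C(C)(C)C)C[C@@H](OCc2ccc(OC)cc2)CC=C)OC(C)(C)O1 | intermediate
21 | (4S,6R)-6-[(tert-butyldimethylsilyl)oxy]-7-[(4R,6R)-2,2-dimethyl-6-nonyl-1,3-dioxan-4-yl]hept-1-en-4-ol | CCCCCCCCC[C@@H]1C[C@H](C[C@H](O[Si](C)(C)C(C)(C)C)C[C@@H](O)CC=C)OC(C)(C)O1 | intermediate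
22 | (4S,6S)-6-[(tert-butyldimethylsilyl)oxy]-7-[(4R,6R)-2,2-dimethyl-6-nonyl-1,3-dioxan-4-yl]hept-1-en-4-yl prop-2-enoate | CCCCCCCCC[C@@H]1C[C@H](C[C@H](O[Si](C)(C)C(C)(C)C)C[C@@H](OC(=O)C=C)CC=C)OC(C)(C)O1 | intermediate
23 | (6S)-6-[(2S)-2-[(tert-butyldimethylsilyl)oxy]-3-[(4R,6R)-2,2-dimethyl-6-nonyl-1,3-dioxan-4-yl]propyl]-5,6-dihydro-2H-pyran-2-one | CCCCCCCCC[C@@H]1C[C@H](C[C@H](O[Si](C)(C)C(C)(C)C)C[C@@H]2CC=CC(=O)O2)OC(C)(C)O1 | intermediate
24 | (6S)-6-[(2S,4R,6R)-2,4,6-trihydroxypentadecyl]-5,6-dihydro-2H-pyran-2-one | CCCCCCCCC[C@@H](O)C[C@@H](O)C[C@H](O)C[C@@H]1CC=CC(=O)O1 | target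

**Step count and risks**

Total steps: 14. Longest linear sequence: 13 (steps 2 to 14, from 5).

Steps most likely to fail:

Step 7. The silyl migration may be incomplete, the relay carbanion may be protonated before it reaches the epoxide, or the hindered carbanion may open the epoxide too slowly. The fallback forms the same C4′–C5′ bond with normal polarity. It sets out from 13, which is rearranged (n-BuLi, THF/HMPA) and quenched with water to 2-[(2R,4S)-2-[(tert-butyldimethylsilyl)oxy]-4-[(4-methoxyphenyl)methoxy]hept-6-en-1-yl]-1,3-dithiane F1. Hydrolysis (MeI, CaCO3, aq MeCN) would give (3R,5S)-3-[(tert-butyldimethylsilyl)oxy]-5-[(4-methoxyphenyl)methoxy]oct-7-enal F2. A Mukaiyama aldol addition of 2-(trimethylsilyloxy)undec-1-ene (BF3·OEt2, CH2Cl2, −78 °C) would rely on 1,3-anti induction from the β-silyloxy group; if that induction is weak, a boron aldol of undecan-2-one with the matching antipode of Ipc2BCl would reinforce it. The product would be (4S,6S,8S)-6-[(tert-butyldimethylsilyl)oxy]-8-hydroxy-4-[(4-methoxyphenyl)methoxy]nonadec-1-en-10-one F3. Narasaka–Prasad reduction (Et2BOMe, NaBH4), now directed by the C4′ hydroxyl, comes back to the route at 19.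

Step 2. Catalyst-controlled facial selectivity may be poor on this β-oxygenated alcohol, the sense of induction may be opposite to that assigned (the antipodal ligand would correct this), or the transfer hydrogenation may stall. The fallback sets out from 5: Parikh–Doering oxidation (SO3·pyridine, DMSO, i-Pr2NEt) to [(4R)-2,2-dimethyl-1,3-dioxolan-4-yl]acetaldehyde F4, then Brown allylation with (−)-Ipc2B(allyl) (Et2O, −78 °C; NaOH/H2O2 work-up), which comes back to the route at 6.

Step 14. Under acid the liberated C2′ hydroxyl may add in conjugate fashion to the unsaturated lactone, or the lactone may open. The fallback reverses the order of events. It sets out from 22, which is deprotected first (48% aq HF, MeCN) to (4S,6S,8R,10R)-6,8,10-trihydroxynonadec-1-en-4-yl prop-2-enoate F5. Ring-closing metathesis of this unprotected triol (second-generation Grubbs catalyst, CH2Cl2, 40 °C) arrives directly at 24, so the unsaturated lactone never meets acid.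

**Further compounds**

F1 | step 7 | 2-[(2R,4S)-2-[(tert-butyldimethylsilyl)oxy]-4-[(4-methoxyphenyl)methoxy]hept-6-en-1-yl]-1,3-dithiane | C1(SCCCS1)C[C@H](O[Si](C)(C)C(C)(C)C)C[C@@H](OCc1ccc(OC)cc1)CC=C
F2 | step 7 | (3R,5S)-3-[(tert-butyldimethylsilyl)oxy]-5-[(4-methoxyphenyl)methoxy]oct-7-enal | O=CC[C@H](O[Si](C)(C)C(C)(C)C)C[C@@H](OCc1ccc(OC)cc1)CC=C
F3 | step 7 | (4S,6S,8S)-6-[(tert-butyldimethylsilyl)oxy]-8-hydroxy-4-[(4-methoxyphenyl)methoxy]nonadec-1-en-10-one | CCCCCCCCCC(=O)C[C@@H](O)C[C@H](O[Si](C)(C)C(C)(C)C)C[C@@H](OCc1ccc(OC)cc1)CC=C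
F4 | step 2 | [(4R)-2,2-dimethyl-1,3-dioxolan-4-yl]acetaldehyde | O=CC[C@@H]1COC(C)(C)O1
F5 | step 14 | (4S,6S,8R,10R)-6,8,10-trihydroxynonadec-1-en-4-yl prop-2-enoate | CCCCCCCCC[C@@H](O)C[C@@H](O)C[C@H](O)C[C@@H](OC(=O)C=C)CC=C
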